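**Plan**

1. Numbering: ring C1 (lactone CH–O), C2=C3, C4–C5 (epoxide), C6=C7 (C7–CO2Me), C8 (OAc), C9 (ester O), C10 (ring fusion); lactone C11 (α-carbon), C12 (C=O), C13 (=CH2).
2. Enabling feature: the α-methylene-γ-butyrolactone ring (O–C1–C10–C11–C12) shares the C1–C10 bond with the ten-membered carbocycle; C1 (CH–O) next to C10 (bearing C11(=C13)–C12) is the retron of a 2-(bromomethyl)acrylate adding through C10 to a C1 aldehyde.
3. Cuts, in retrosynthetic order: C9–O acyl; C1–C10 together with O–C12 (both rings at once); C10–C11 and C13–Br; C8–OAc and the C8–C9 epoxide; C7–C8; C6=C7; C3–C4 (enyne).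
4. Forward: the C1–C6 cis-epoxy aldehyde is made first and extended by Wittig reaction (C6=C7) and copper-mediated Stille coupling (C7–C8). The C8/C9 oxygens and the C10–C13 bromomethylacrylate follow, then one chromium step closes carbocycle and lactone together, and the C9 ester is attached last.
5. Stereochemistry: C4/C5 and C8/C9 come from two Sharpless epoxidations (C8 inverted by acetate opening), C1/C10 from the chromium chair transition state steered by C9, and the side-chain epoxide from a third Sharpless epoxidation. Alkene geometries come from the (Z)-iodoacrylate, Lindlar reduction, the iodo-Wittig reaction and the SN2′ bromination.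

Key step: step 16

Assumption: the C10 carbinol created in step 12 is carried as a mixture of epimers, because step 13 turns C10 into an alkene carbon; its SMILES therefore has no descriptor at C10.

**Route**

Step 1
Reactants: 1 ethyl (2Z)-3-iodoprop-2-enoate; 2 4-methoxybenzyl propargyl ether
Product: 3 ethyl (2Z)-6-(4-methoxybenzyloxy)hex-2-en-4-ynoate
Conditions: Pd(PPh3)2Cl2 (2 mol %), CuI (4 mol %), Et3N, THF, 0 °C to rt
Reagents that add atoms: none
Why: Sonogashira coupling of an alkenyl iodide with a terminal alkyne is stereoretentive, so the Z alkene that becomes C4=C5 is fixed here while ester and PMB ether are spectators.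

Step 2
Reactants: 3 ethyl (2Z)-6-(4-methoxybenzyloxy)hex-2-en-4-ynoate
Product: 4 (2Z)-6-(4-methoxybenzyloxy)hex-2-en-4-yn-1-ol
Conditions: DIBAL-H (2.2 equiv), CH2Cl2, −78 °C; Rochelle salt work-up
Reagents that add atoms: none
Why: Hydride reduction of the conjugated ester with DIBAL-H at low temperature should give the C6 allylic alcohol without 1,4-reduction or loss of the Z geometry.

Step 3
Reactants: 4 (2Z)-6-(4-methoxybenzyloxy)hex-2-en-4-yn-1-ol
Product: 5 alkynyl cis-epoxy alcohol
Conditions: Ti(OiPr)4 (20 mol %), diethyl D-(−)-tartrate (24 mol %), t-BuOOH, 4 Å molecular sieves, CH2Cl2, −20 °C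
Reagents that add atoms: tert-butyl hydroperoxide, CC(C)(C)OO
Why: Sharpless asymmetric epoxidation touches only the hydroxyl-bearing allylic alkene, and D-(−)-tartrate should deliver oxygen to the face that makes C5 R and C4 S (cis-epoxide, oxirane 2R,3S); the enantiomeric purity usual for Z-allylic alcohols is upgraded in step 8.

Step 4
Reactants: 5 alkynyl cis-epoxy alcohol
Product: 6 (Z)-alkenyl cis-epoxy alcohol
Conditions: H2 (1 atm), Pd/CaCO3 poisoned with Pb(OAc)2, quinoline, EtOAc, rt
Reagents that add atoms: none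
Why: Lindlar semihydrogenation adds hydrogen syn to the alkyne and stops at the Z alkene C2=C3, the epoxide and the benzylic ether being inert on the poisoned catalyst.

Step 5
Reactants: 6 (Z)-alkenyl cis-epoxy alcohol
Product: 7 cis-epoxy aldehyde
Conditions: Dess–Martin periodinane, NaHCO3, CH2Cl2, 0 °C
Reagents that add atoms: none
Why: Buffered Dess–Martin oxidation should turn the primary alcohol into the C6 aldehyde under near-neutral conditions that neither epimerise C5 nor open the epoxide.

Step 6
Reactants: 7 cis-epoxy aldehyde; 8 methyl (triphenylphosphoranylidene)acetate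
Product: 10 (Z)-α-iodoenoate, via iodo ylide 9 (not isolated)
Conditions: 8, N-iodosuccinimide, CH2Cl2, −20 °C; then K2CO3, 7, −20 °C to rt
Reagents that add atoms: N-iodosuccinimide, O=C1CCC(=O)N1I
Why: Wittig olefination with the stabilised α-iodo ylide places the ester trans to C5, as stabilised ylides do, which with iodine on C7 is the Z iodoenoate and fixes the C6=C7 geometry of the target.

Step 7
Reactants: 10 (Z)-α-iodoenoate; 11 (2E)-3-(tributylstannyl)prop-2-en-1-ol
Product: 12 dienol (C8=C9 E, free C10 hydroxyl)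
Conditions: copper thiophene-2-carboxylate Cu(O2CC4H3S) (1.5 equiv), NMP, 0 °C to rt
Reagents that add atoms: none
Why: Copper-mediated Stille-type coupling (tin-to-copper exchange, then coupling of the alkenylcopper with the alkenyl iodide) should join C7 to C8 with retention at both alkenes and avoids zerovalent palladium, which would ionise the vinyl epoxide.

Step 8
Reactants: 12 dienol
Product: 13 bis-epoxide alcohol
Conditions: Ti(OiPr)4 (20 mol %), diethyl L-(+)-tartrate (24 mol %), t-BuOOH, 4 Å molecular sieves, CH2Cl2, −20 °C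
Reagents that add atoms: tert-butyl hydroperoxide, CC(C)(C)OO
Why: Sharpless asymmetric epoxidation of the E-allylic alcohol is reagent-controlled, L-(+)-tartrate giving the trans-epoxide with C8 S and C9 S, and material from the minor enantiomer of 5 becomes a diastereomer that should be separable here.

Step 9
Reactants: 13 bis-epoxide alcohol
Product: 14 C8 acetate 9,10-diol
Conditions: Ti(OiPr)4 (1.5 equiv), AcOH (2 equiv), CH2Cl2, 0 °C
Reagents that add atoms: acetic acid, CC(O)=O
Why: Titanium-assisted opening of a 2,3-epoxy alcohol by a carboxylic acid occurs at the carbon remote from the carbinol, here the allylic C8, with inversion, giving the C8 R acetate beside the unchanged C9 S oxygen (erythro), while the non-chelating C4–C5 epoxide should react much more slowly.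

Step 10
Reactants: 14 C8 acetate 9,10-diol
Product: 15 bis(triethylsilyl) ether
Conditions: Et3SiOTf, 2,6-lutidine, CH2Cl2, −78 °C
Reagents that add atoms: triethylsilyl trifluoromethanesulfonate, CC[Si](CC)(CC)OS(=O)(=O)C(F)(F)F
Why: Silylation with the silyl triflate is fast at −78 °C, so both hydroxyls should be capped before the C8 acetate can migrate or the C9 hydroxyl can lactonise onto the C7 ester.

Step 11
Reactants: 15 bis(triethylsilyl) ether
Product: 16 C10 aldehyde
Conditions: (COCl)2, DMSO, CH2Cl2, −78 to −40 °C; then Et3N, −78 °C, cold pH 7 quench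
Reagents that add atoms: none
Why: Under Swern conditions a primary triethylsilyl ether is cleaved by the chlorosulfonium salt and oxidised directly to the aldehyde while the secondary silyl ether stays, and the low temperature should suppress β-elimination of the C8 acetate.

Step 12
Reactants: 16 C10 aldehyde; 17 methyl propiolate
Product: 19 Morita–Baylis–Hillman-type alcohol (C10 epimers), via vinylalane 18 (not isolated)
Conditions: 17, DIBAL-H, N-methylmorpholine N-oxide, THF, 0 °C; then 16, 0 °C
Reagents that add atoms: none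
Why: Vinylalumination (hydroalumination of the propiolate to the α-alumino acrylate, then addition to the aldehyde) gives the Morita–Baylis–Hillman adduct without the amine base that would eliminate the β-acetate, and the new C10 carbinol centre is of no consequence.

Step 13
Reactants: 19 Morita–Baylis–Hillman-type alcohol
Product: 20 (Z)-allylic bromide
Conditions: N-bromosuccinimide, Me2S, CH2Cl2, 0 °C; then 19, 0 °C to rt
Reagents that add atoms: N-bromosuccinimide, O=C1CCC(=O)N1Br
Why: Corey–Kim-type activation of the allylic hydroxyl and SN2′ attack of bromide at C13 should give the transposed primary bromide with the Z geometry (C9 cis to CH2Br) that is known to result from Morita–Baylis–Hillman alcohols.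

Step 14
Reactants: 20 (Z)-allylic bromide
Product: 21 C1 allylic alcohol
Conditions: DDQ, CH2Cl2–pH 7 buffer, 0 °C
Reagents that add atoms: none
Why: Oxidative cleavage of the 4-methoxybenzyl ether by DDQ is near-neutral and should spare the allylic bromide, silyl ether, acetate and epoxide, the buffer preventing acid-promoted attack of the freed hydroxyl on C4.

Step 15
Reactants: 21 C1 allylic alcohol
Product: 22 seco (Z)-enal bromide
Conditions: Dess–Martin periodinane, NaHCO3, CH2Cl2, 0 °C; used at once
Reagents that add atoms: none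
Why: Buffered Dess–Martin oxidation of the Z-allylic alcohol should give the Z enal without isomerisation and without touching the allylic bromide.

Step 16
Reactants: 22 seco (Z)-enal bromide
Product: 24 C9 triethylsilyl ether of the bicyclic lactone, via hydroxy ester 23 (not isolated)
Conditions: CrCl2 (10 equiv), THF, 2 mM, slow addition of 22, rt
Reagents that add atoms: none
Why: Two equivalents of divalent chromium reduce the allylic C–Br bond to a trivalent allylchromium that adds through C10, with allylic transposition, to the C1 aldehyde in a six-membered Zimmerman–Traxler chair, forming C1–C10 and the C11=C13 methylene, after which the chromium alkoxide attacks the C12 methyl ester and expels methoxide. The closest known reaction type is the intramolecular Nozaki–Hiyama allylation of 2-(bromomethyl)acrylates onto aldehydes, which is established for α-methylene lactones fused to ten-membered carbocycles. The carbocycle closes by 10-exo-trig addition to the carbonyl group and the lactone by 5-exo-trig acyl substitution. C1 and C10 are set together: the chair with the C9 branch equatorial on the equilibrating allylchromium should give the anti adduct and hence the trans ring fusion, and the C9 triethylsilyloxy group, held outward on the folding chain, selects which faces of C10 and of the aldehyde meet. The step needs ring closure over oligomerisation, 1,2- over 1,4-addition and tolerance of epoxide, acetate and enoate; high dilution, the turn elements already in the chain (Z enal, cis-epoxide, ring-cis C6=C7) and the non-basic, aldehyde-selective organochromium reagent should secure these.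

Step 17
Reactants: 24 C9 triethylsilyl ether of the bicyclic lactone
Product: 25 C9 alcohol of the bicyclic lactone
Conditions: HF·pyridine, pyridine, THF, 0 °C
Reagents that add atoms: none
Why: Fluoride cleavage of the secondary triethylsilyl ether is fast under pyridine-buffered conditions that should leave the epoxide, the acetate, the lactone and the methyl ester alone.

Step 18
Reactants: 26 angelic acid
Product: 27 (2Z)-2-methylbut-2-en-1-ol
Conditions: LiAlH4, Et2O, 0 °C to rt
Reagents that add atoms: none
Why: Hydride reduction of the carboxylic acid gives the allylic alcohol with the Z alkene intact.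

Step 19
Reactants: 27 (2Z)-2-methylbut-2-en-1-ol
Product: 28 [(2R,3S)-2,3-dimethyloxiran-2-yl]methanol
Conditions: Ti(OiPr)4 (10 mol %), diethyl D-(−)-tartrate (12 mol %), t-BuOOH, 4 Å molecular sieves, CH2Cl2, −20 °C
Reagents that add atoms: tert-butyl hydroperoxide, CC(C)(C)OO
Why: Sharpless asymmetric epoxidation with D-(−)-tartrate should give the (2R,3S)-epoxy alcohol, which keeps the two ring methyl groups trans as in the Z alkene and maps onto the (2S,3S) acid.

Step 20
Reactants: 28 [(2R,3S)-2,3-dimethyloxiran-2-yl]methanol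
Product: 29 (2S,3S)-2,3-dimethyloxirane-2-carboxylic acid
Conditions: RuCl3 hydrate (cat.), NaIO4, CCl4–MeCN–H2O, rt
Reagents that add atoms: water, O
Why: Ruthenium tetroxide generated from RuCl3 and periodate oxidises the primary alcohol through the aldehyde hydrate to the acid without opening the epoxide, and the C2 descriptor changes only because the substituent priorities change.

Step 21
Reactants: 25 C9 alcohol of the bicyclic lactone; 29 (2S,3S)-2,3-dimethyloxirane-2-carboxylic acid
Product: 31 target CNP0077533.1, via mixed anhydride 30 (not isolated)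
Conditions: 29, 2,4,6-trichlorobenzoyl chloride, Et3N, toluene, rt; then 25, DMAP, toluene, rt
Reagents that add atoms: none
Why: Yamaguchi esterification activates the hindered α,α-disubstituted acid as its mixed anhydride, which DMAP should transfer to the C9 hydroxyl with retention at C9 and without touching the epoxides.

**Compound list**

1 | ethyl (2Z)-3-iodoprop-2-enoate | CCOC(=O)/C=C\I | starting material
2 | 1-methoxy-4-[(prop-2-yn-1-yloxy)methyl]benzene (4-methoxybenzyl propargyl ether) | C#CCOCc1ccc(OC)cc1 | starting material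
3 | ethyl (2Z)-6-[(4-methoxyphenyl)methoxy]hex-2-en-4-ynoate | CCOC(=O)/C=C\C#CCOCc1ccc(OC)cc1 | intermediate
4 | (2Z)-6-[(4-methoxyphenyl)methoxy]hex-2-en-4-yn-1-ol | OC/C=C\C#CCOCc1ccc(OC)cc1 | intermediate
5 | [(2R,3S)-3-{3-[(4-methoxyphenyl)methoxy]prop-1-yn-1-yl}oxiran-2-yl]methanol | COc1ccc(COCC#C[C@@H]2O[C@@H]2CO)cc1 | intermediate
6 | [(2R,3S)-3-{(1Z)-3-[(4-methoxyphenyl)methoxy]prop-1-en-1-yl}oxiran-2-yl]methanol | COc1ccc(COC/C=C\[C@@H]2O[C@@H]2CO)cc1 | intermediate
7 | (2S,3S)-3-{(1Z)-3-[(4-methoxyphenyl)methoxy]prop-1-en-1-yl}oxirane-2-carbaldehyde | COc1ccc(COC/C=C\[C@@H]2O[C@@H]2C=O)cc1 | intermediate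
8 | methyl (triphenylphosphoranylidene)acetate | COC(=O)C=P(c1ccccc1)(c1ccccc1)c1ccccc1 | starting material
9 | methyl iodo(triphenylphosphoranylidene)acetate (iodo ylide, formed in the flask) | COC(=O)C(I)=P(c1ccccc1)(c1ccccc1)c1ccccc1 | intermediate
10 | methyl (2Z)-2-iodo-3-[(2R,3S)-3-{(1Z)-3-[(4-methoxyphenyl)methoxy]prop-1-en-1-yl}oxiran-2-yl]prop-2-enoate | COc1ccc(COC/C=C\[C@@H]2O[C@@H]2/C=C(\I)C(=O)OC)cc1 | intermediate
11 | (2E)-3-(tributylstannyl)prop-2-en-1-ol | CCCC[Sn](CCCC)(CCCC)/C=C/CO | starting material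
12 | methyl (2E,3E)-5-hydroxy-2-{[(2R,3S)-3-{(1Z)-3-[(4-methoxyphenyl)methoxy]prop-1-en-1-yl}oxiran-2-yl]methylidene}pent-3-enoate | COc1ccc(COC/C=C\[C@@H]2O[C@@H]2/C=C(/C(=O)OC)\C=C\CO)cc1 | intermediate
13 | methyl (2E)-2-[(2S,3S)-3-(hydroxymethyl)oxiran-2-yl]-3-[(2R,3S)-3-{(1Z)-3-[(4-methoxyphenyl)methoxy]prop-1-en-1-yl}oxiran-2-yl]prop-2-enoate | COc1ccc(COC/C=C\[C@@H]2O[C@@H]2/C=C(/C(=O)OC)[C@@H]2O[C@H]2CO)cc1 | intermediate
14 | methyl (2E)-2-[(1R,2S)-1-(acetyloxy)-2,3-dihydroxypropyl]-3-[(2R,3S)-3-{(1Z)-3-[(4-methoxyphenyl)methoxy]prop-1-en-1-yl}oxiran-2-yl]prop-2-enoate | COc1ccc(COC/C=C\[C@@H]2O[C@@H]2/C=C(/C(=O)OC)[C@@H](OC(C)=O)[C@@H](O)CO)cc1 | intermediate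
15 | methyl (2E)-2-{(1R,2S)-1-(acetyloxy)-2,3-bis[(triethylsilyl)oxy]propyl}-3-[(2R,3S)-3-{(1Z)-3-[(4-methoxyphenyl)methoxy]prop-1-en-1-yl}oxiran-2-yl]prop-2-enoate | COc1ccc(COC/C=C\[C@@H]2O[C@@H]2/C=C(/C(=O)OC)[C@@H](OC(C)=O)[C@@H](O[Si](CC)(CC)CC)CO[Si](CC)(CC)CC)cc1 | intermediate
16 | methyl (2E)-2-{(1R,2R)-1-(acetyloxy)-3-oxo-2-[(triethylsilyl)oxy]propyl}-3-[(2R,3S)-3-{(1Z)-3-[(4-methoxyphenyl)methoxy]prop-1-en-1-yl}oxiran-2-yl]prop-2-enoate | COc1ccc(COC/C=C\[C@@H]2O[C@@H]2/C=C(/C(=O)OC)[C@@H](OC(C)=O)[C@@H](O[Si](CC)(CC)CC)C=O)cc1 | intermediate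
17 | methyl prop-2-ynoate (methyl propiolate) | C#CC(=O)OC | starting material
18 | [1-(methoxycarbonyl)ethenyl]bis(2-methylpropyl)aluminium (vinylalane, formed in the flask as its N-methylmorpholine N-oxide complex) | C=C(C(=O)OC)[Al](CC(C)C)CC(C)C | intermediate
19 | dimethyl (4S,5R,6E)-5-(acetyloxy)-3-hydroxy-2-methylidene-6-{[(2R,3S)-3-{(1Z)-3-[(4-methoxyphenyl)methoxy]prop-1-en-1-yl}oxiran-2-yl]methylidene}-4-[(triethylsilyl)oxy]heptanedioate, both epimers at the carbinol (C10) | COc1ccc(COC/C=C\[C@@H]2O[C@@H]2/C=C(/C(=O)OC)[C@@H](OC(C)=O)[C@@H](O[Si](CC)(CC)CC)C(O)C(=C)C(=O)OC)cc1 | intermediate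
20 | dimethyl (2Z,4S,5R,6E)-5-(acetyloxy)-2-(bromomethyl)-6-{[(2R,3S)-3-{(1Z)-3-[(4-methoxyphenyl)methoxy]prop-1-en-1-yl}oxiran-2-yl]methylidene}-4-[(triethylsilyl)oxy]hept-2-enedioate | COc1ccc(COC/C=C\[C@@H]2O[C@@H]2/C=C(/C(=O)OC)[C@@H](OC(C)=O)[C@@H](O[Si](CC)(CC)CC)/C=C(\CBr)C(=O)OC)cc1 | intermediate
21 | dimethyl (2Z,4S,5R,6E)-5-(acetyloxy)-2-(bromomethyl)-6-{[(2R,3S)-3-[(1Z)-3-hydroxyprop-1-en-1-yl]oxiran-2-yl]methylidene}-4-[(triethylsilyl)oxy]hept-2-enedioate | OC/C=C\[C@@H]1O[C@@H]1/C=C(/C(=O)OC)[C@@H](OC(C)=O)[C@@H](O[Si](CC)(CC)CC)/C=C(\CBr)C(=O)OC | intermediate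
22 | dimethyl (2Z,4S,5R,6E)-5-(acetyloxy)-2-(bromomethyl)-6-{[(2R,3S)-3-[(1Z)-3-oxoprop-1-en-1-yl]oxiran-2-yl]methylidene}-4-[(triethylsilyl)oxy]hept-2-enedioate (key-step precursor) | O=C/C=C\[C@@H]1O[C@@H]1/C=C(/C(=O)OC)[C@@H](OC(C)=O)[C@@H](O[Si](CC)(CC)CC)/C=C(\CBr)C(=O)OC | intermediate
23 | ten-membered hydroxy ester (ring-opened lactone of 24: C1 R carbinol, C10 S bearing the 1-(methoxycarbonyl)ethenyl group; formed in the flask as its chromium alkoxide) | C=C(C(=O)OC)[C@H]1[C@H](O)/C=C\[C@@H]2O[C@@H]2/C=C(/C(=O)OC)[C@@H](OC(C)=O)[C@H]1O[Si](CC)(CC)CC | intermediate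
24 | C9 triethylsilyl ether of the bicyclic lactone (C1 R, C4 S, C5 R, C8 R, C9 S, C10 S; key-step product) | C=C1C(=O)O[C@@H]2/C=C\[C@@H]3O[C@@H]3/C=C(/C(=O)OC)[C@@H](OC(C)=O)[C@@H](O[Si](CC)(CC)CC)[C@@H]12 | intermediate
25 | C9 alcohol of the bicyclic lactone | C=C1C(=O)O[C@@H]2/C=C\[C@@H]3O[C@@H]3/C=C(/C(=O)OC)[C@@H](OC(C)=O)[C@@H](O)[C@@H]12 | intermediate
26 | angelic acid, (2Z)-2-methylbut-2-enoic acid | C/C=C(/C)C(O)=O | starting material
27 | (2Z)-2-methylbut-2-en-1-ol | C/C=C(/C)CO | intermediate
28 | [(2R,3S)-2,3-dimethyloxiran-2-yl]methanol | OC[C@@]1(C)O[C@H]1C | intermediate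
29 | (2S,3S)-2,3-dimethyloxirane-2-carboxylic acid | OC(=O)[C@@]1(C)O[C@H]1C | intermediate
30 | (2S,3S)-2,3-dimethyloxirane-2-carboxylic 2,4,6-trichlorobenzoic anhydride (formed in the flask) | O=C(OC(=O)c1c(Cl)cc(Cl)cc1Cl)[C@@]1(C)O[C@H]1C | intermediate
31 | target CNP0077533.1: C9 (2S,3S)-2,3-dimethyloxirane-2-carboxylate of 25 (C1 R, C4 S, C5 R, C8 R, C9 S, C10 S) | C=C1C(=O)O[C@@H]2/C=C\[C@@H]3O[C@@H]3/C=C(/C(=O)OC)[C@@H](OC(C)=O)[C@@H](OC(=O)[C@@]3(C)O[C@H]3C)[C@@H]12 | target

**Step count**

Total: 21 steps. Longest linear sequence: 18 steps (steps 1–17 and 21); the side-chain acid takes steps 18–20.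

**Steps most likely to fail**

Step 16. The ring closure may pass through the competing transition state, so that the aldehyde is attacked on its other face, or chain coupling may outrun cyclisation. The fallback sets out from 22. Indium powder in THF–H2O at high dilution should stop at the ten-membered hydroxy ester. If this is the C1-epimeric hydroxy ester F1, Dess–Martin oxidation gives the ten-membered C1 ketone F2. NaBH4/CeCl3 reduction from the outer face of the ring then gives hydroxy ester 23, and catalytic DMAP in toluene closes the lactone, coming back to the route at 24.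

Step 7. The alkenylcopper formed by tin-to-copper exchange may open the vinyl epoxide in an SN2′ sense, or the exchange may be too slow. The fallback sets out from 7. Knoevenagel condensation of trimethyl phosphonoacetate with 3-[(tert-butyldimethylsilyl)oxy]propanal (TiCl4, N-methylmorpholine) gives the alkylidene phosphonate F3. Its γ-deprotonation (LiN(SiMe3)2, THF, −78 °C) and Horner–Wadsworth–Emmons reaction of the resulting α-carbanion with 7 give the triene silyl ether F4. Bu4NF buffered with AcOH then frees the C10 hydroxyl, coming back to the route at 12.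

Step 12. The aldehyde may lose acetic acid by β-elimination, or the acetyl group may migrate to the new aluminium alkoxide. The fallback sets out from 16. Methyl 3-(phenylselanyl)propanoate F5, made by adding benzeneselenol to methyl acrylate, is converted to its lithium enolate (LDA, THF, −78 °C) and added to 16 to give the selenide aldol adduct F6. Oxidation with H2O2/pyridine at 0 °C and selenoxide syn-elimination come back to the route at 19.

**Further compounds**

F1 | step 16 | C1-epimeric hydroxy ester | C=C(C(=O)OC)[C@H]1[C@@H](O)/C=C\[C@@H]2O[C@@H]2/C=C(/C(=O)OC)[C@@H](OC(C)=O)[C@H]1O[Si](CC)(CC)CC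
F2 | step 16 | ten-membered C1 ketone | C=C(C(=O)OC)[C@H]1C(=O)/C=C\[C@@H]2O[C@@H]2/C=C(/C(=O)OC)[C@@H](OC(C)=O)[C@H]1O[Si](CC)(CC)CC
F3 | step 7 | alkylidene phosphonate, methyl 5-[(tert-butyldimethylsilyl)oxy]-2-(dimethoxyphosphoryl)pent-2-enoate | COC(=O)C(=CCCO[Si](C)(C)C(C)(C)C)P(=O)(OC)OC
F4 | step 7 | triene silyl ether (tert-butyldimethylsilyl ether of 12) | COc1ccc(COC/C=C\[C@@H]2O[C@@H]2/C=C(/C(=O)OC)\C=C\CO[Si](C)(C)C(C)(C)C)cc1
F5 | step 12 | methyl 3-(phenylselanyl)propanoate | COC(=O)CC[Se]c1ccccc1
F6 | step 12 | selenide aldol adduct | COc1ccc(COC/C=C\[C@@H]2O[C@@H]2/C=C(/C(=O)OC)[C@@H](OC(C)=O)[C@@H](O[Si](CC)(CC)CC)C(O)C(C[Se]c3ccccc3)C(=O)OC)cc1
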